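**Plan**

- Retrosynthetic cuts, in order: the Si–O bond and the two epoxide C–O bonds; the ring bond between the quaternary carbon (CH3, pyranonyl) and the neighbouring CH that carries the 1,1-disubstituted vinyl group (retro-6π); the sp2–sp2 single bond joining the central (Z)-alkene of the opened triene to the side-chain (E)-alkene (Stille); the pyranone-side C=C (aldol/dehydration) and the CH(OH)–CH(CH3) bond of the side chain (aldol).
- Enabling feature: in the 7-oxabicyclo[4.1.0]hept-2-ene core, C4 (quaternary) and C5 (CH) are adjacent sp3 carbons with their large groups cis, bridged by C3=C2 and the C1–C6 epoxide. Without the epoxide oxygen this is a cis-5,6-disubstituted cyclohexa-1,3-diene, the retron of a thermal disrotatory 6π electrocyclisation of a (2E,4Z,6E)-triene.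
- Forward order: an alkenyl iodide carrying the complete side chain (7 steps) and a (2E,4Z)-dienylstannane carrying the pyranone (6 steps) are joined by Stille coupling; the tetraene closes in the same flask to the only carbocycle; epoxidation and desilylation finish the synthesis.
- Stereochemistry: the two side-chain centres come from an Evans syn-aldol (auxiliary control). The two ring carbons made in the key step are fixed relative to each other by orbital symmetry and alkene geometry. Their absolute sense is relayed only weakly from the side chain and is secured by separating diastereomers. The epoxide carbons follow by substrate control, with attack anti to both large cis substituents.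

Key step: step 14

Remark: the C–O stereocentre of the iodide fragment lies two bonds from the ring-closing terminus, so only weak torquoselectivity is assumed; the unwanted cis-diastereomer is removed by chromatography.
Remark: 2-bromo-3,3-diethoxyprop-1-ene (2-bromoacrolein diethyl acetal) is taken as a catalogue compound.

**Route**

Step 1
Reactants: 1 2-bromo-3,3-diethoxyprop-1-ene; 2 propyne
Product: 3 2-(diethoxymethyl)pent-1-en-3-yne
Conditions: PdCl2(PPh3)2 (cat.), CuI (cat.), Et3N, THF, 45 °C, sealed vessel
Reagents that add atoms: none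
Why: Sonogashira coupling of an alkenyl bromide with a terminal alkyne is routine, the acetal is inert to the amine base, and no stereocentre is formed.

Step 2
Reactants: 3 2-(diethoxymethyl)pent-1-en-3-yne
Product: 5 (3E)-2-(diethoxymethyl)-4-iodopenta-1,3-diene, via alkenylzirconocene chloride 4 (not isolated)
Conditions: Cp2ZrHCl, THF, 20 °C; then I2, 0 °C, dark
Reagents that add atoms: iodine (II)
Why: Hydrozirconation adds Zr–H syn across the alkyne (much faster than across the 1,1-disubstituted alkene) with zirconium on the less hindered, methyl-bearing carbon remote from the branched vinyl acetal, and iodinolysis with retention should give the (E)-2-iodoalkene.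

Step 3
Reactants: 5 (3E)-2-(diethoxymethyl)-4-iodopenta-1,3-diene
Product: 6 (3E)-4-iodo-2-methylidenepent-3-enal
Conditions: oxalic acid (cat.), acetone–H2O, 20 °C; used at once
Reagents that add atoms: water (O)
Why: Acid-catalysed hydrolysis of an α,β-unsaturated acetal proceeds under very mild conditions through the allyl-stabilised oxocarbenium ion and leaves the alkenyl iodide geometry untouched.

Step 4
Reactants: 6 (3E)-4-iodo-2-methylidenepent-3-enal; 7 (4R)-4-benzyl-3-propanoyl-1,3-oxazolidin-2-one
Product: 8 (4R)-4-benzyl-3-[(2R,3R,5E)-3-hydroxy-6-iodo-2-methyl-4-methylidenehept-5-enoyl]-1,3-oxazolidin-2-one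
Conditions: 7, Bu2BOTf, i-Pr2NEt, CH2Cl2, 0 °C; then 6, −78 to 0 °C; H2O2, MeOH, pH 7 buffer
Reagents that add atoms: none
Why: Evans syn-aldol: the (Z)-boron enolate of 7 adds through a Zimmerman–Traxler chair in which the benzyl group of the (R)-auxiliary shields one enolate face, so both new centres (2R,3R, syn) are set in one event; α-substituted enals are good partners.

Step 5
Reactants: 8 (4R)-4-benzyl-3-[(2R,3R,5E)-3-hydroxy-6-iodo-2-methyl-4-methylidenehept-5-enoyl]-1,3-oxazolidin-2-one
Product: 9 (2R,3R,5E)-3-hydroxy-6-iodo-N-methoxy-N,2-dimethyl-4-methylidenehept-5-enamide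
Conditions: MeNH(OMe)·HCl, AlMe3, THF, −20 to 0 °C; aq. HCl work-up
Reagents that add atoms: N,O-dimethylhydroxylamine hydrochloride (CNOC.Cl)
Why: Weinreb transamidation with the aluminium amide, assisted by the free β-hydroxyl, should cleave the auxiliary without epimerisation or retro-aldol.

Step 6
Reactants: 9 (2R,3R,5E)-3-hydroxy-6-iodo-N-methoxy-N,2-dimethyl-4-methylidenehept-5-enamide
Product: 10 (2R,3R,5E)-6-iodo-N-methoxy-N,2-dimethyl-4-methylidene-3-(triethylsilyloxy)hept-5-enamide
Conditions: Et3SiOTf, 2,6-lutidine, CH2Cl2, −78 °C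
Reagents that add atoms: triethylsilyl triflate (CC[Si](CC)(CC)OS(=O)(=O)C(F)(F)F)
Why: Silylation blocks the allylic hydroxyl so that it can neither direct the later epoxidation nor suffer retro-aldol, and the triethylsilyl group is chosen because buffered fluoride removes it at the end.

Step 7
Reactants: 10 (2R,3R,5E)-6-iodo-N-methoxy-N,2-dimethyl-4-methylidene-3-(triethylsilyloxy)hept-5-enamide
Product: 11 (4R,5R,7E)-8-iodo-4-methyl-6-methylidene-5-(triethylsilyloxy)non-7-en-3-one
Conditions: EtMgBr, THF, 0 °C; aq. NH4Cl
Reagents that add atoms: ethylmagnesium bromide (CC[Mg]Br)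
Why: Weinreb ketone synthesis: the chelated tetrahedral intermediate prevents over-addition, and the alkenyl iodide, the diene and the silyl ether are inert to the Grignard reagent at 0 °C.

Step 8
Reactants: 12 methyl 2-methyl-3-oxopentanoate; 13 N-methoxy-N-methylpropanamide
Product: 15 6-ethyl-4-hydroxy-3,5-dimethyl-2H-pyran-2-one, via triketo ester 14 (not isolated)
Conditions: 12, NaH then n-BuLi, THF, 0 °C; 13, 0 °C; aq. HCl; crude in PhMe, DBU, 80 °C
Reagents that add atoms: none
Why: γ-Acylation of the β-keto ester dianion followed by base-mediated lactonisation (enol oxygen onto the ester) is the standard entry to 4-hydroxy-3,5-dimethyl-2-pyranones.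

Step 9
Reactants: 15 6-ethyl-4-hydroxy-3,5-dimethyl-2H-pyran-2-one
Product: 16 2-ethyl-6-methoxy-3,5-dimethyl-4H-pyran-4-one
Conditions: MeOTf (1.05 equiv), CH2Cl2, 20 °C; aq. NaHCO3
Reagents that add atoms: methyl triflate (COS(=O)(=O)C(F)(F)F)
Why: Under neutral conditions a hard methyl sulfonate alkylates the more basic lactone carbonyl oxygen of a 4-hydroxy-2-pyranone, and loss of the proton should give the 2-methoxy-4-pyranone, the known regiochemistry for this heterocycle.

Step 10
Reactants: 17 prop-2-yn-1-ol
Product: 19 (2Z)-2-methyl-3-(tributylstannyl)prop-2-en-1-ol, via alkenylmagnesium bromide 18 (not isolated)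
Conditions: MeMgBr (3 equiv), CuI (cat.), THF–Et2O, −10 to 20 °C; then Bu3SnCl, 0 to 20 °C; aq. NH4Cl
Reagents that add atoms: methylmagnesium bromide (C[Mg]Br); tributyltin chloride (CCCC[Sn](Cl)(CCCC)CCCC)
Why: Copper-catalysed anti-carbomagnesiation of propargyl alcohol places methyl on C2 and magnesium on C3 cis to the chelating alkoxide, and stannylation of the alkenylmagnesium with retention fixes the (Z)-geometry needed for the central alkene of the triene.

Step 11
Reactants: 19 (2Z)-2-methyl-3-(tributylstannyl)prop-2-en-1-ol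
Product: 20 (2Z)-2-methyl-3-(tributylstannyl)prop-2-enal
Conditions: MnO2, CH2Cl2, 20 °C
Reagents that add atoms: none
Why: MnO2 oxidises the allylic alcohol selectively to the enal without touching the C–Sn bond or the alkene geometry.

Step 12
Reactants: 16 2-ethyl-6-methoxy-3,5-dimethyl-4H-pyran-4-one; 20 (2Z)-2-methyl-3-(tributylstannyl)prop-2-enal
Product: 21 2-[(4Z)-3-hydroxy-4-methyl-5-(tributylstannyl)pent-4-en-2-yl]-6-methoxy-3,5-dimethyl-4H-pyran-4-one (mixture of diastereomers)
Conditions: 16, LiN(SiMe3)2, THF, −78 °C; then 20, −78 °C; aq. NH4Cl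
Reagents that add atoms: none
Why: The CH2 of the 2-ethyl group is deprotonated as a vinylogous ester enolate and adds 1,2 to the enal (aldol addition); the two new stereocentres are removed in the next step.

Step 13
Reactants: 21 2-[(4Z)-3-hydroxy-4-methyl-5-(tributylstannyl)pent-4-en-2-yl]-6-methoxy-3,5-dimethyl-4H-pyran-4-one
Product: 23 2-methoxy-3,5-dimethyl-6-[(2E,4Z)-4-methyl-5-(tributylstannyl)penta-2,4-dien-2-yl]-4H-pyran-4-one, via allylic mesylate 22 (not isolated)
Conditions: MsCl, Et3N, CH2Cl2, 0 °C; then DBU, 20 °C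
Reagents that add atoms: none
Why: Mesylation and E1cB elimination through the acidic position next to the pyranone should give the conjugated (E)-alkene (pyranone trans to the chain, the thermodynamically preferred geometry), while the (Z)-alkenylstannane is not involved.

Step 14
Reactants: 23 2-methoxy-3,5-dimethyl-6-[(2E,4Z)-4-methyl-5-(tributylstannyl)penta-2,4-dien-2-yl]-4H-pyran-4-one; 11 (4R,5R,7E)-8-iodo-4-methyl-6-methylidene-5-(triethylsilyloxy)non-7-en-3-one
Product: 25 2-methoxy-3,5-dimethyl-6-[(1R,6R)-1,3,5-trimethyl-6-[(3R,4R)-4-methyl-5-oxo-3-(triethylsilyloxy)hept-1-en-2-yl]cyclohexa-2,4-dien-1-yl]-4H-pyran-4-one, via tetraene 24 (not isolated)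
Conditions: Pd2(dba)3 (cat.), AsPh3, CuI (cat.), DMF, 40 °C, dark; then PhMe, 110 °C, dark; chromatography
Reagents that add atoms: none
Why: Stille coupling (oxidative addition of zerovalent palladium into the C–I bond of 11, copper-assisted transmetalation of 23 with retention, reductive elimination) should give the (2E,4Z,6E)-tetraene 24, whose (Z) central alkene holds the two trisubstituted termini within reach, and heating then drives a thermal 6π disrotatory electrocyclisation; the closest known reaction type is the cross-coupling/6π-electrocyclisation sequence used to assemble cyclohexadienyl-pyranone polypropionates. The six-membered carbocycle closes in the suprafacial, disrotatory mode, all six triene carbons becoming ring atoms. The quaternary carbon and the adjacent CH are set relative to each other by orbital symmetry and the E geometry of both terminal alkenes: the two outside groups (pyranonyl and the 1,1-disubstituted vinyl unit) finish cis, the inside CH3 and H cis. Their absolute sense depends on torquoselectivity, for which the only control element is the C–OSiEt3 stereocentre acting through the cross-conjugated C(=CH2) spacer; no strong bias can be claimed, so 25 is expected together with its (1S,6S) diastereomer, which differs from it as a diastereomer and is removed by chromatography. The step also needs site selectivity (only the triene with the Z central bond can reach the s-cis,s-cis geometry, the exocyclic methylene being cross-conjugated and attached through an E alkene), preference for ring closure over [1,7]-hydrogen shift from the inside CH3 (helped by the twist that the methyl groups impose on the triene) and retention of all alkene geometries, secured by the stereospecific, fluoride-free coupling and exclusion of light.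

Step 15
Reactants: 25 2-methoxy-3,5-dimethyl-6-[(1R,6R)-1,3,5-trimethyl-6-[(3R,4R)-4-methyl-5-oxo-3-(triethylsilyloxy)hept-1-en-2-yl]cyclohexa-2,4-dien-1-yl]-4H-pyran-4-one
Product: 26 2-methoxy-3,5-dimethyl-6-[(1R,4R,5R,6S)-2,4,6-trimethyl-5-[(3R,4R)-4-methyl-5-oxo-3-(triethylsilyloxy)hept-1-en-2-yl]-7-oxabicyclo[4.1.0]hept-2-en-4-yl]-4H-pyran-4-one
Conditions: mCPBA (1 equiv), NaHCO3, CH2Cl2, −20 to 0 °C
Reagents that add atoms: mCPBA (O=C(OO)c1cccc(Cl)c1)
Why: Prilezhaev epoxidation should take the C4=C5 ring alkene next to C6–H, because C2=C3 is flanked by the quaternary carbon and feels the inductive pull of the pyranone and the exocyclic methylene is 1,1-disubstituted and deactivated by the allylic silyloxy group; the peracid approaches anti to the pseudoaxial side chain and the pyranonyl group, which are cis, and this sets both epoxide carbons.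

Step 16
Reactants: 26 2-methoxy-3,5-dimethyl-6-[(1R,4R,5R,6S)-2,4,6-trimethyl-5-[(3R,4R)-4-methyl-5-oxo-3-(triethylsilyloxy)hept-1-en-2-yl]-7-oxabicyclo[4.1.0]hept-2-en-4-yl]-4H-pyran-4-one
Product: 27 2-[(1R,4R,5R,6S)-5-[(3R,4R)-3-hydroxy-4-methyl-5-oxohept-1-en-2-yl]-2,4,6-trimethyl-7-oxabicyclo[4.1.0]hept-2-en-4-yl]-6-methoxy-3,5-dimethyl-4H-pyran-4-one
Conditions: HF·pyridine, pyridine, THF, 0 °C
Reagents that add atoms: none
Why: Buffered fluoride cleaves the triethylsilyl ether without the base that would cause retro-aldol and without the strong acid that would open the vinyl epoxide; no stereocentre is touched.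

**Compound list**

1 | 2-bromo-3,3-diethoxyprop-1-ene | C=C(Br)C(OCC)OCC | starting material
2 | propyne | CC#C | starting material
3 | 2-(diethoxymethyl)pent-1-en-3-yne | C=C(C#CC)C(OCC)OCC | intermediate
4 | chloro[(2E)-4-(diethoxymethyl)penta-2,4-dien-2-yl]zirconocene (not isolated) | C=C(/C=C(\C)[Zr](Cl)(C1C=CC=C1)C1C=CC=C1)C(OCC)OCC | intermediate
5 | (3E)-2-(diethoxymethyl)-4-iodopenta-1,3-diene | C=C(/C=C(\C)I)C(OCC)OCC | intermediate
6 | (3E)-4-iodo-2-methylidenepent-3-enal | C=C(/C=C(\C)I)C=O | intermediate
7 | (4R)-4-benzyl-3-propanoyl-1,3-oxazolidin-2-one | CCC(=O)N1[C@H](Cc2ccccc2)COC1=O | starting material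
8 | (4R)-4-benzyl-3-[(2R,3R,5E)-3-hydroxy-6-iodo-2-methyl-4-methylidenehept-5-enoyl]-1,3-oxazolidin-2-one | C=C(/C=C(\C)I)[C@H](O)[C@@H](C)C(=O)N1[C@H](Cc2ccccc2)COC1=O | intermediate
9 | (2R,3R,5E)-3-hydroxy-6-iodo-N-methoxy-N,2-dimethyl-4-methylidenehept-5-enamide | C=C(/C=C(\C)I)[C@H](O)[C@@H](C)C(=O)N(C)OC | intermediate
10 | (2R,3R,5E)-6-iodo-N-methoxy-N,2-dimethyl-4-methylidene-3-(triethylsilyloxy)hept-5-enamide | C=C(/C=C(\C)I)[C@H](O[Si](CC)(CC)CC)[C@@H](C)C(=O)N(C)OC | intermediate
11 | (4R,5R,7E)-8-iodo-4-methyl-6-methylidene-5-(triethylsilyloxy)non-7-en-3-one | C=C(/C=C(\C)I)[C@H](O[Si](CC)(CC)CC)[C@@H](C)C(=O)CC | intermediate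
12 | methyl 2-methyl-3-oxopentanoate | CCC(=O)C(C)C(=O)OC | starting material
13 | N-methoxy-N-methylpropanamide | CCC(=O)N(C)OC | starting material
14 | methyl 2,4-dimethyl-3,5-dioxoheptanoate (not isolated; stereocentres undefined) | CCC(=O)C(C)C(=O)C(C)C(=O)OC | intermediate
15 | 6-ethyl-4-hydroxy-3,5-dimethyl-2H-pyran-2-one | CCc1oc(=O)c(C)c(O)c1C | intermediate
16 | 2-ethyl-6-methoxy-3,5-dimethyl-4H-pyran-4-one | CCc1oc(OC)c(C)c(=O)c1C | intermediate
17 | prop-2-yn-1-ol | C#CCO | starting material
18 | bromo[(1Z)-3-(bromomagnesiooxy)-2-methylprop-1-en-1-yl]magnesium (not isolated) | C/C(CO[Mg]Br)=C/[Mg]Br | intermediate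
19 | (2Z)-2-methyl-3-(tributylstannyl)prop-2-en-1-ol | CCCC[Sn](CCCC)(CCCC)/C=C(/C)CO | intermediate
20 | (2Z)-2-methyl-3-(tributylstannyl)prop-2-enal | CCCC[Sn](CCCC)(CCCC)/C=C(/C)C=O | intermediate
21 | 2-[(4Z)-3-hydroxy-4-methyl-5-(tributylstannyl)pent-4-en-2-yl]-6-methoxy-3,5-dimethyl-4H-pyran-4-one (mixture of diastereomers at the two sp3 chain carbons) | COc1oc(C(C)C(O)/C(C)=C\[Sn](CCCC)(CCCC)CCCC)c(C)c(=O)c1C | intermediate
22 | methanesulfonate of 21 (not isolated; mixture of diastereomers) | COc1oc(C(C)C(OS(C)(=O)=O)/C(C)=C\[Sn](CCCC)(CCCC)CCCC)c(C)c(=O)c1C | intermediate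
23 | 2-methoxy-3,5-dimethyl-6-[(2E,4Z)-4-methyl-5-(tributylstannyl)penta-2,4-dien-2-yl]-4H-pyran-4-one | COc1oc(/C(C)=C/C(C)=C\[Sn](CCCC)(CCCC)CCCC)c(C)c(=O)c1C | intermediate
24 | 2-methoxy-3,5-dimethyl-6-[(2E,4Z,6E,9R,10R)-4,6,10-trimethyl-8-methylidene-11-oxo-9-(triethylsilyloxy)trideca-2,4,6-trien-2-yl]-4H-pyran-4-one (not isolated) | COc1oc(/C(C)=C/C(C)=C\C(C)=C\C(=C)[C@H](O[Si](CC)(CC)CC)[C@@H](C)C(=O)CC)c(C)c(=O)c1C | intermediate
25 | 2-methoxy-3,5-dimethyl-6-[(1R,6R)-1,3,5-trimethyl-6-[(3R,4R)-4-methyl-5-oxo-3-(triethylsilyloxy)hept-1-en-2-yl]cyclohexa-2,4-dien-1-yl]-4H-pyran-4-one | C=C([C@H](O[Si](CC)(CC)CC)[C@@H](C)C(=O)CC)[C@H]1C(C)=CC(C)=C[C@@]1(C)c1oc(OC)c(C)c(=O)c1C | intermediate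
26 | 2-methoxy-3,5-dimethyl-6-[(1R,4R,5R,6S)-2,4,6-trimethyl-5-[(3R,4R)-4-methyl-5-oxo-3-(triethylsilyloxy)hept-1-en-2-yl]-7-oxabicyclo[4.1.0]hept-2-en-4-yl]-4H-pyran-4-one | C=C([C@H](O[Si](CC)(CC)CC)[C@@H](C)C(=O)CC)[C@H]1[C@]2(C)O[C@@H]2C(C)=C[C@@]1(C)c1oc(OC)c(C)c(=O)c1C | intermediate
27 | 2-[(1R,4R,5R,6S)-5-[(3R,4R)-3-hydroxy-4-methyl-5-oxohept-1-en-2-yl]-2,4,6-trimethyl-7-oxabicyclo[4.1.0]hept-2-en-4-yl]-6-methoxy-3,5-dimethyl-4H-pyran-4-one (CNP0233636.2) | C=C([C@H](O)[C@@H](C)C(=O)CC)[C@H]1[C@]2(C)O[C@@H]2C(C)=C[C@@]1(C)c1oc(OC)c(C)c(=O)c1C | target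

**Step count**

Total step count: 16. Longest linear sequence: 10 steps (steps 1–7 and 14–16, from 1 to 27).

**Steps most likely to fail**

1. Step 14. What may go wrong: little or no torquoselectivity from the remote silyloxy stereocentre, so that both cis-diastereomers form in similar amounts; loss of the triene to a [1,7]-hydrogen shift; or elimination of the β-silyloxy ketone during heating.
Fallback (ring before stereocentres; sets out from 6 and returns at 27): Luche reduction of 6 (NaBH4, CeCl3·7H2O, MeOH, 0 °C) would give (3E)-4-iodo-2-methylidenepent-3-en-1-ol F1, which is silylated (t-BuMe2SiCl, imidazole) to tert-butyl{[(3E)-4-iodo-2-methylidenepent-3-en-1-yl]oxy}dimethylsilane F2. The same Stille coupling with 23 and heating would lead, through the achiral tetraene F3 (not isolated), to the racemic cis-cyclohexadiene silyl ether F4, a closure that needs no torquoselectivity. mCPBA would then give the racemic epoxide F5, Bu4NF the racemic allylic alcohol F6 and MnO2 the racemic enal F7. A reagent-controlled syn-aldol of pentan-3-one through its (Z)-enol diisopinocampheylborinate [(Ipc)2BOTf antipode that attacks the aldehyde re face, i-Pr2NEt, CH2Cl2, −78 °C; H2O2] would convert the two ring antipodes into 27 and the ring-antipodal diastereomer F8, which are separated by chromatography.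

2. Step 15. What may go wrong: epoxidation at the other ring alkene or at the exocyclic methylene, attack on the face syn to the side chain, over-oxidation, or acid-induced opening of the vinyl epoxide.
Fallback (reagent control in place of substrate control; sets out from 25 and returns at 26, no new compound): a Shi epoxidation with the fructose-derived ketone antipode whose spiro transition state delivers oxygen to the face anti to the side chain (KHSO5, K2CO3 buffer near pH 10.5, MeCN–dimethoxymethane–water, 0 °C). This dioxirane method is known to pick the more electron-rich, less hindered alkene of a conjugated diene and works without acid.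

3. Step 13. What may go wrong: E/Z scrambling in the base-mediated elimination, capture of the allylic mesylate by chloride with allylic shift, or protodestannylation by the ammonium salts.
Fallback (olefination in place of aldol/dehydration; sets out from 16 and returns at 23, replacing steps 12 and 13): 16 is deprotonated with LiN(SiMe3)2 (2 equiv) and C-phosphorylated with ClP(O)(OEt)2 to give diethyl [1-(6-methoxy-3,5-dimethyl-4-oxo-4H-pyran-2-yl)ethyl]phosphonate F9. Its lithium salt and aldehyde 20 then undergo Horner–Wadsworth–Emmons olefination (THF, −78 to 0 °C) to give 23 directly, so that no leaving group and no ammonium salt meets the stannane.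

Further compounds
F1 | step 14 | (3E)-4-iodo-2-methylidenepent-3-en-1-ol | C=C(/C=C(\C)I)CO
F2 | step 14 | tert-butyl{[(3E)-4-iodo-2-methylidenepent-3-en-1-yl]oxy}dimethylsilane | C=C(/C=C(\C)I)CO[Si](C)(C)C(C)(C)C
F3 | step 14 | achiral (2E,4Z,6E)-tetraene silyl ether, the analogue of 24 with CH2OSi(t-Bu)Me2 in place of the aldol chain (not isolated) | COc1oc(/C(C)=C/C(C)=C\C(C)=C\C(=C)CO[Si](C)(C)C(C)(C)C)c(C)c(=O)c1C
F4 | step 14 | racemic cis-cyclohexadiene silyl ether, relative configuration as in 25 (one enantiomer drawn) | C=C(CO[Si](C)(C)C(C)(C)C)[C@H]1C(C)=CC(C)=C[C@@]1(C)c1oc(OC)c(C)c(=O)c1C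
F5 | step 14 | racemic epoxide silyl ether, relative configuration as in 26 (one enantiomer drawn) | C=C(CO[Si](C)(C)C(C)(C)C)[C@H]1[C@]2(C)O[C@@H]2C(C)=C[C@@]1(C)c1oc(OC)c(C)c(=O)c1C
F6 | step 14 | racemic epoxy allylic alcohol, relative configuration as in 26 (one enantiomer drawn) | C=C(CO)[C@H]1[C@]2(C)O[C@@H]2C(C)=C[C@@]1(C)c1oc(OC)c(C)c(=O)c1C
F7 | step 14 | racemic epoxy enal, relative configuration as in 26 (one enantiomer drawn) | C=C(C=O)[C@H]1[C@]2(C)O[C@@H]2C(C)=C[C@@]1(C)c1oc(OC)c(C)c(=O)c1C
F8 | step 14 | 2-[(1S,4S,5S,6R)-5-[(3R,4R)-3-hydroxy-4-methyl-5-oxohept-1-en-2-yl]-2,4,6-trimethyl-7-oxabicyclo[4.1.0]hept-2-en-4-yl]-6-methoxy-3,5-dimethyl-4H-pyran-4-one | C=C([C@H](O)[C@@H](C)C(=O)CC)[C@@H]1[C@@]2(C)O[C@H]2C(C)=C[C@]1(C)c1oc(OC)c(C)c(=O)c1C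
F0 | step 15 | none | none
F9 | step 13 | diethyl [1-(6-methoxy-3,5-dimethyl-4-oxo-4H-pyran-2-yl)ethyl]phosphonate | CCOP(=O)(OCC)C(C)c1oc(OC)c(C)c(=O)c1C
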